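**Plan**

- Ring A is numbered C1 (CO2Me), C2 (O-aryl), C3 (H), C4 (Me), C5 (prenyl), C6 (OH); ring B is the dimethoxybenzyl alcohol ring. Retrosynthesis first removes the carboxyl carbon from C1 (phenol-directed formylation, then oxidation) and takes ring A back to a cyclohexenone. It then cuts the C5–CH2 bond to the prenyl group, and last the C2–O diaryl ether bond.
- The enabling feature is that ring A carries oxygen at C2 and C6 and methyl at C4, the pattern of symmetric 5-methylcyclohexane-1,3-dione. In that dione C5 is the alpha-prime carbon of the C6 carbonyl, and the C2–O–ring B ether is a vinylogous ester.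
- Forward: ring B phenol 4 (formylation, reduction, silylation of 2,4-dimethoxyphenol) is joined to chloroenone 6, and the prenyl chain is attached at C5. Ring A is then aromatised through its silyl dienol ether, and the C1 carboxyl carbon, the methyl ester and the free CH2OH follow.
- No ring is formed in the route; ring B is bought and ring A is only dehydrogenated.
- The target has no stereocentre. The two centres of the dihydro intermediates (C5 methyl, and C6 set trans by anti alkylation) vanish on aromatisation.

Key step: step 6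

Assumption: because the target is achiral, every chiral intermediate is a racemate; its SMILES shows one enantiomer with the correct relative configuration.

**Route**

Step 1
Reactants: 1 2,4-dimethoxyphenol
Product: 2 2-hydroxy-3,5-dimethoxybenzaldehyde
Conditions: MgCl2, Et3N, (CH2O)n, MeCN, reflux; dilute HCl work-up
Reagents that add atoms: paraformaldehyde (formaldehyde), C=O
Why: Magnesium phenoxide-mediated ortho-formylation (Casnati–Skattebøl) should occur at the only free ortho position of 1, a second formaldehyde acting as hydride acceptor to give the salicylaldehyde.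

Step 2
Reactants: 2 2-hydroxy-3,5-dimethoxybenzaldehyde
Product: 3 2-(hydroxymethyl)-4,6-dimethoxyphenol
Conditions: NaBH4, MeOH–THF, 0 °C; neutral work-up
Reagents that add atoms: none
Why: Hydride reduction of the aryl aldehyde by NaBH4 should give the benzylic alcohol, and a neutral work-up avoids ionisation of the electron-rich salicyl alcohol.

Step 3
Reactants: 3 2-(hydroxymethyl)-4,6-dimethoxyphenol
Product: 4 2-[(tert-butyldimethylsilyl)oxymethyl]-4,6-dimethoxyphenol
Conditions: TBSCl (1.05 equiv), imidazole, CH2Cl2, 0 °C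
Reagents that add atoms: tert-butyldimethylsilyl chloride, CC(C)(C)[Si](C)(C)Cl
Why: Selective O-silylation of the primary benzylic hydroxyl is expected because the di-ortho-substituted phenol is silylated more slowly and its silyl ether is the less stable one.

Step 4
Reactants: 5 5-methylcyclohexane-1,3-dione
Product: 6 racemic 3-chloro-5-methylcyclohex-2-en-1-one
Conditions: (COCl)2, cat. DMF, CH2Cl2, 0 °C to rt; used promptly
Reagents that add atoms: oxalyl chloride, O=C(Cl)C(=O)Cl
Why: Beta-chloroenone formation by O-acylation of the enol and chloride addition-elimination has no regiochemical issue because the two carbonyl groups of 5 are equivalent.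

Step 5
Reactants: 6 racemic 3-chloro-5-methylcyclohex-2-en-1-one; 4 2-[(tert-butyldimethylsilyl)oxymethyl]-4,6-dimethoxyphenol
Product: 7 racemic 3-[2-(tert-butyldimethylsilyloxymethyl)-4,6-dimethoxyphenoxy]-5-methylcyclohex-2-en-1-one
Conditions: K2CO3, DMF, rt to 50 °C
Reagents that add atoms: none
Why: Nucleophilic vinylic substitution (addition-elimination) of the phenoxide at the beta-carbon of the chloroenone should give the vinylogous aryl ester, attack at an sp2 carbon tolerating the two ortho substituents of the phenoxide.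

Step 6
Reactants: 7 racemic 3-[2-(tert-butyldimethylsilyloxymethyl)-4,6-dimethoxyphenoxy]-5-methylcyclohex-2-en-1-one; 8 prenyl bromide (1-bromo-3-methylbut-2-ene)
Product: 10 racemic trans-3-[2-(tert-butyldimethylsilyloxymethyl)-4,6-dimethoxyphenoxy]-5-methyl-6-(3-methylbut-2-enyl)cyclohex-2-en-1-one (5S*,6R*), via lithium alpha-prime enolate 9 (not isolated)
Conditions: LiN(iPr)2 (1.1 equiv), THF, −78 °C; then 8, DMPU, −78 to 0 °C
Reagents that add atoms: none
Why: LiN(iPr)2 at −78 °C should remove irreversibly the proton on the CH2 next to the carbonyl (alpha-prime, the future C5 of ring A) and not the gamma proton on the CH2 next to the aryloxy-bearing carbon, as is usual for vinylogous esters under kinetic control. The cross-conjugated lithium enolate 9 then displaces bromide at the primary carbon of 8 (SN2), forming the bond from C5 of ring A to the prenyl CH2; this is a Stork–Danheiser alkylation with an aryl instead of an alkyl group on the ether oxygen. No ring closes in this step. The one new stereocentre (C6 of the enone) should arise by approach of the halide anti to the neighbouring pseudoaxial methyl group, giving the trans isomer under substrate control, and it is erased on aromatisation. The step needs alpha-prime over gamma deprotonation, C- over O-alkylation and mono- over dialkylation, which the vinylogous ester, the lithium counter-ion paired with a soft allylic bromide, and complete enolate formation before addition of the halide should secure.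

Step 7
Reactants: 10 racemic trans-3-[2-(tert-butyldimethylsilyloxymethyl)-4,6-dimethoxyphenoxy]-5-methyl-6-(3-methylbut-2-enyl)cyclohex-2-en-1-one
Product: 12 racemic 2-(tert-butyldimethylsilyloxy)-4-[2-(tert-butyldimethylsilyloxymethyl)-4,6-dimethoxyphenoxy]-6-methyl-1-(3-methylbut-2-enyl)cyclohexa-1,3-diene, via lithium enolate 11 (not isolated)
Conditions: LiN(iPr)2, THF, −78 °C; then TBSCl, DMPU, −78 °C to rt; NaHCO3 work-up
Reagents that add atoms: tert-butyldimethylsilyl chloride, CC(C)(C)[Si](C)(C)Cl
Why: Kinetic deprotonation of the remaining alpha-prime hydrogen and O-silylation of the lithium enolate (silyl enol ether formation) should give the silyloxy diene, and a gamma-derived regioisomer, if formed, would lead to the same arene in step 8.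

Step 8
Reactants: 12 racemic 2-(tert-butyldimethylsilyloxy)-4-[2-(tert-butyldimethylsilyloxymethyl)-4,6-dimethoxyphenoxy]-6-methyl-1-(3-methylbut-2-enyl)cyclohexa-1,3-diene
Product: 13 tert-butyl-[5-[2-(tert-butyldimethylsilyloxymethyl)-4,6-dimethoxyphenoxy]-3-methyl-2-(3-methylbut-2-enyl)phenoxy]dimethylsilane
Conditions: DDQ (1.05 equiv), 2,4,6-collidine, PhH, 0 °C to rt
Reagents that add atoms: none
Why: Quinone dehydrogenation of a 1,3-cyclohexadiene (hydride abstraction from the methyl-bearing ring CH to a cation stabilised by both oxygen substituents, then loss of the adjacent ring proton) removes only ring hydrogens, so the new unsaturation cannot be placed toward the prenyl CH2, and the phenol emerges silylated and shielded from further oxidation.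

Step 9
Reactants: 13 tert-butyl-[5-[2-(tert-butyldimethylsilyloxymethyl)-4,6-dimethoxyphenoxy]-3-methyl-2-(3-methylbut-2-enyl)phenoxy]dimethylsilane
Product: 14 5-[2-(tert-butyldimethylsilyloxymethyl)-4,6-dimethoxyphenoxy]-3-methyl-2-(3-methylbut-2-enyl)phenol
Conditions: Cs2CO3 (0.5 equiv), DMF–H2O (10:1), rt
Reagents that add atoms: none
Why: Chemoselective desilylation is expected because phenoxide is a far better leaving group at silicon than an alkoxide, so carbonate in wet DMF cleaves the aryl silyl ether and leaves the benzylic one.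

Step 10
Reactants: 14 5-[2-(tert-butyldimethylsilyloxymethyl)-4,6-dimethoxyphenoxy]-3-methyl-2-(3-methylbut-2-enyl)phenol
Product: 15 6-[2-(tert-butyldimethylsilyloxymethyl)-4,6-dimethoxyphenoxy]-2-hydroxy-4-methyl-3-(3-methylbut-2-enyl)benzaldehyde
Conditions: MgCl2, Et3N, (CH2O)n, THF, reflux; buffered NH4Cl/dilute HCl work-up
Reagents that add atoms: paraformaldehyde (formaldehyde), C=O
Why: In the Casnati–Skattebøl ortho-formylation the magnesium phenoxide delivers formaldehyde within a chelate to the only free ortho carbon (C1, between the two oxygens, the other ortho carbon bearing the prenyl group), so the para CH and ring B should stay untouched.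

Step 11
Reactants: 15 6-[2-(tert-butyldimethylsilyloxymethyl)-4,6-dimethoxyphenoxy]-2-hydroxy-4-methyl-3-(3-methylbut-2-enyl)benzaldehyde
Product: 16 6-[2-(tert-butyldimethylsilyloxymethyl)-4,6-dimethoxyphenoxy]-2-hydroxy-4-methyl-3-(3-methylbut-2-enyl)benzoic acid
Conditions: NaClO2, NaH2PO4, 2-methylbut-2-ene (large excess), t-BuOH–THF–H2O, 0 °C to rt
Reagents that add atoms: sodium chlorite, [Na+].[O-]Cl=O
Why: Pinnick oxidation converts the aldehyde to the acid under buffered conditions, the excess 2-methylbut-2-ene scavenging HOCl so that the prenyl alkene and the electron-rich rings should be spared.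

Step 12
Reactants: 16 6-[2-(tert-butyldimethylsilyloxymethyl)-4,6-dimethoxyphenoxy]-2-hydroxy-4-methyl-3-(3-methylbut-2-enyl)benzoic acid
Product: 17 methyl 6-[2-(tert-butyldimethylsilyloxymethyl)-4,6-dimethoxyphenoxy]-2-hydroxy-4-methyl-3-(3-methylbut-2-enyl)benzoate
Conditions: MeI, KHCO3, DMF, rt
Reagents that add atoms: iodomethane, CI
Why: SN2 esterification of the carboxylate with iodomethane should be selective because hydrogen carbonate is too weak a base to deprotonate the hydrogen-bonded phenol.

Step 13
Reactants: 17 methyl 6-[2-(tert-butyldimethylsilyloxymethyl)-4,6-dimethoxyphenoxy]-2-hydroxy-4-methyl-3-(3-methylbut-2-enyl)benzoate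
Product: 18 methyl 2-hydroxy-6-[2-(hydroxymethyl)-4,6-dimethoxyphenoxy]-4-methyl-3-(3-methylbut-2-enyl)benzoate (CNP0583011.0)
Conditions: Bu4NF, AcOH (1:1), THF, 0 °C to rt
Reagents that add atoms: none
Why: Fluoride-driven cleavage of the primary silyl ether under buffered, non-acidic conditions should free the benzylic alcohol without acid-promoted cyclisation of the ortho-prenylphenol to a chroman.

**Compound list**

1 | 2,4-dimethoxyphenol | COc1ccc(O)c(OC)c1 | starting material
2 | 2-hydroxy-3,5-dimethoxybenzaldehyde | O=Cc1cc(OC)cc(OC)c1O | intermediate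
3 | 2-(hydroxymethyl)-4,6-dimethoxyphenol | OCc1cc(OC)cc(OC)c1O | intermediate
4 | 2-[(tert-butyldimethylsilyl)oxymethyl]-4,6-dimethoxyphenol | CC(C)(C)[Si](C)(C)OCc1cc(OC)cc(OC)c1O | intermediate
5 | 5-methylcyclohexane-1,3-dione | CC1CC(=O)CC(=O)C1 | starting material
6 | racemic 3-chloro-5-methylcyclohex-2-en-1-one | C[C@H]1CC(Cl)=CC(=O)C1 | intermediate
7 | racemic 3-[2-(tert-butyldimethylsilyloxymethyl)-4,6-dimethoxyphenoxy]-5-methylcyclohex-2-en-1-one | C[C@H]1CC(Oc2c(CO[Si](C)(C)C(C)(C)C)cc(OC)cc2OC)=CC(=O)C1 | intermediate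
8 | prenyl bromide (1-bromo-3-methylbut-2-ene) | CC(C)=CCBr | starting material
9 | racemic lithium 5-[2-(tert-butyldimethylsilyloxymethyl)-4,6-dimethoxyphenoxy]-3-methylcyclohexa-1,5-dien-1-olate (alpha-prime enolate of 7) | C[C@H]1CC(Oc2c(CO[Si](C)(C)C(C)(C)C)cc(OC)cc2OC)=CC([O-])=C1.[Li+] | intermediate
10 | racemic trans-3-[2-(tert-butyldimethylsilyloxymethyl)-4,6-dimethoxyphenoxy]-5-methyl-6-(3-methylbut-2-enyl)cyclohex-2-en-1-one (5S*,6R*) | C[C@H]1CC(Oc2c(CO[Si](C)(C)C(C)(C)C)cc(OC)cc2OC)=CC(=O)[C@@H]1CC=C(C)C | intermediate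
11 | racemic lithium 5-[2-(tert-butyldimethylsilyloxymethyl)-4,6-dimethoxyphenoxy]-3-methyl-2-(3-methylbut-2-enyl)cyclohexa-1,5-dien-1-olate (enolate of 10) | C[C@H]1CC(Oc2c(CO[Si](C)(C)C(C)(C)C)cc(OC)cc2OC)=CC([O-])=C1CC=C(C)C.[Li+] | intermediate
12 | racemic 2-(tert-butyldimethylsilyloxy)-4-[2-(tert-butyldimethylsilyloxymethyl)-4,6-dimethoxyphenoxy]-6-methyl-1-(3-methylbut-2-enyl)cyclohexa-1,3-diene | C[C@H]1CC(Oc2c(CO[Si](C)(C)C(C)(C)C)cc(OC)cc2OC)=CC(O[Si](C)(C)C(C)(C)C)=C1CC=C(C)C | intermediate
13 | tert-butyl-[5-[2-(tert-butyldimethylsilyloxymethyl)-4,6-dimethoxyphenoxy]-3-methyl-2-(3-methylbut-2-enyl)phenoxy]dimethylsilane | Cc1cc(Oc2c(CO[Si](C)(C)C(C)(C)C)cc(OC)cc2OC)cc(O[Si](C)(C)C(C)(C)C)c1CC=C(C)C | intermediate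
14 | 5-[2-(tert-butyldimethylsilyloxymethyl)-4,6-dimethoxyphenoxy]-3-methyl-2-(3-methylbut-2-enyl)phenol | Cc1cc(Oc2c(CO[Si](C)(C)C(C)(C)C)cc(OC)cc2OC)cc(O)c1CC=C(C)C | intermediate
15 | 6-[2-(tert-butyldimethylsilyloxymethyl)-4,6-dimethoxyphenoxy]-2-hydroxy-4-methyl-3-(3-methylbut-2-enyl)benzaldehyde | O=Cc1c(Oc2c(CO[Si](C)(C)C(C)(C)C)cc(OC)cc2OC)cc(C)c(CC=C(C)C)c1O | intermediate
16 | 6-[2-(tert-butyldimethylsilyloxymethyl)-4,6-dimethoxyphenoxy]-2-hydroxy-4-methyl-3-(3-methylbut-2-enyl)benzoic acid | OC(=O)c1c(Oc2c(CO[Si](C)(C)C(C)(C)C)cc(OC)cc2OC)cc(C)c(CC=C(C)C)c1O | intermediate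
17 | methyl 6-[2-(tert-butyldimethylsilyloxymethyl)-4,6-dimethoxyphenoxy]-2-hydroxy-4-methyl-3-(3-methylbut-2-enyl)benzoate | COC(=O)c1c(Oc2c(CO[Si](C)(C)C(C)(C)C)cc(OC)cc2OC)cc(C)c(CC=C(C)C)c1O | intermediate
18 | methyl 2-hydroxy-6-[2-(hydroxymethyl)-4,6-dimethoxyphenoxy]-4-methyl-3-(3-methylbut-2-enyl)benzoate | COC(=O)c1c(Oc2c(CO)cc(OC)cc2OC)cc(C)c(CC=C(C)C)c1O | target

**Step count**

Total: 13 steps. Longest linear sequence: 12 steps (from 1 through steps 1–3 and 5–13); the branch from 5 joins at step 5.

**Steps most likely to fail**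

Step 6. The enolate may attack the aryloxy-bearing carbon of a second molecule (addition-elimination with loss of the phenoxide), or proton exchange between product and enolate may lead to double alkylation. The fallback sets out from 5 and returns at 10; it performs the same alkylation on an alkyl vinylogous ester and introduces ring B afterwards. Condensation of 5 with 2-methylpropan-1-ol (TsOH, PhMe, water removal) gives racemic 3-(2-methylpropoxy)-5-methylcyclohex-2-en-1-one F1. LiN(iPr)2 in THF at −78 °C converts it into its lithium alpha-prime enolate F2, which is alkylated with 8 to racemic trans-3-(2-methylpropoxy)-5-methyl-6-(3-methylbut-2-enyl)cyclohex-2-en-1-one F3. Dilute aqueous HCl in THF at rt hydrolyses the enol ether to racemic trans-5-methyl-4-(3-methylbut-2-enyl)cyclohexane-1,3-dione F4. Oxalyl chloride should then react at the less hindered carbonyl, remote from the prenyl group, to give racemic trans-3-chloro-5-methyl-6-(3-methylbut-2-enyl)cyclohex-2-en-1-one F5. Displacement of chloride by phenol 4 (K2CO3, DMF) gives 10.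

Step 8. The quinone may go on to abstract hydride from the benzylic-allylic CH2 of the prenyl group, or the acidic hydroquinone may hydrolyse the dienol ether back to the enone before dehydrogenation. The fallback sets out from 10 and returns at 14. Enolate 11, generated as in step 7, is quenched with PhSeBr to give racemic 3-[2-(tert-butyldimethylsilyloxymethyl)-4,6-dimethoxyphenoxy]-5-methyl-6-(3-methylbut-2-enyl)-6-(phenylselanyl)cyclohex-2-en-1-one F6, with selenium expected anti to the methyl group and therefore syn to the ring hydrogen. H2O2 with pyridine in CH2Cl2 at 0 °C oxidises it to the selenoxide F7. Syn elimination into the ring gives 3-[2-(tert-butyldimethylsilyloxymethyl)-4,6-dimethoxyphenoxy]-5-methyl-6-(3-methylbut-2-enyl)cyclohexa-2,5-dien-1-one F8, which tautomerises to phenol 14. Elimination toward the prenyl CH2 can compete here, which is why this sequence is held in reserve.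

Step 10. Carbon–carbon bond formation at C1 may be slow, since this carbon lies between the phenol oxygen and the twisted, di-ortho-substituted aryloxy group, and prolonged heating may degrade the ortho-prenylphenol. The fallback sets out from 14 and returns at 18; it replaces formylation and oxidation by directed ortho-metalation and carboxylation. SEMCl with i-Pr2NEt in CH2Cl2 gives the 2-(trimethylsilyl)ethoxymethyl ether of 14, F9. n-BuLi with TMEDA in THF (−78 to 0 °C) should lithiate between the acetal oxygen and the diaryl ether oxygen, the acetal being the stronger coordinating group, to give the aryllithium F10. Methyl chloroformate at −78 °C traps it as methyl 6-[2-(tert-butyldimethylsilyloxymethyl)-4,6-dimethoxyphenoxy]-4-methyl-3-(3-methylbut-2-enyl)-2-[2-(trimethylsilyl)ethoxymethoxy]benzoate F11. Bu4NF in THF–DMPU with gentle warming removes both silicon-based groups and gives 18.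

**Further compounds**

F1 | step 6 | racemic 3-(2-methylpropoxy)-5-methylcyclohex-2-en-1-one | C[C@H]1CC(OCC(C)C)=CC(=O)C1
F2 | step 6 | racemic lithium 3-methyl-5-(2-methylpropoxy)cyclohexa-1,5-dien-1-olate (alpha-prime enolate of F1) | C[C@H]1CC(OCC(C)C)=CC([O-])=C1.[Li+]
F3 | step 6 | racemic trans-3-(2-methylpropoxy)-5-methyl-6-(3-methylbut-2-enyl)cyclohex-2-en-1-one | C[C@H]1CC(OCC(C)C)=CC(=O)[C@@H]1CC=C(C)C
F4 | step 6 | racemic trans-5-methyl-4-(3-methylbut-2-enyl)cyclohexane-1,3-dione | C[C@H]1CC(=O)CC(=O)[C@@H]1CC=C(C)C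
F5 | step 6 | racemic trans-3-chloro-5-methyl-6-(3-methylbut-2-enyl)cyclohex-2-en-1-one | C[C@H]1CC(Cl)=CC(=O)[C@@H]1CC=C(C)C
F6 | step 8 | racemic 3-[2-(tert-butyldimethylsilyloxymethyl)-4,6-dimethoxyphenoxy]-5-methyl-6-(3-methylbut-2-enyl)-6-(phenylselanyl)cyclohex-2-en-1-one (selenium trans to methyl) | C[C@H]1CC(Oc2c(CO[Si](C)(C)C(C)(C)C)cc(OC)cc2OC)=CC(=O)[C@]1(CC=C(C)C)[Se]c1ccccc1
F7 | step 8 | selenoxide of F6 (mixture at selenium) | C[C@H]1CC(Oc2c(CO[Si](C)(C)C(C)(C)C)cc(OC)cc2OC)=CC(=O)[C@]1(CC=C(C)C)[Se](=O)c1ccccc1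
F8 | step 8 | 3-[2-(tert-butyldimethylsilyloxymethyl)-4,6-dimethoxyphenoxy]-5-methyl-6-(3-methylbut-2-enyl)cyclohexa-2,5-dien-1-one | CC1=C(CC=C(C)C)C(=O)C=C(Oc2c(CO[Si](C)(C)C(C)(C)C)cc(OC)cc2OC)C1
F9 | step 10 | tert-butyl-[[3,5-dimethoxy-2-[3-methyl-4-(3-methylbut-2-enyl)-5-[2-(trimethylsilyl)ethoxymethoxy]phenoxy]phenyl]methoxy]dimethylsilane (SEM ether of 14) | Cc1cc(Oc2c(CO[Si](C)(C)C(C)(C)C)cc(OC)cc2OC)cc(OCOCC[Si](C)(C)C)c1CC=C(C)C
F10 | step 10 | aryllithium from F9, lithiated at C1 of ring A | [Li]c1c(Oc2c(CO[Si](C)(C)C(C)(C)C)cc(OC)cc2OC)cc(C)c(CC=C(C)C)c1OCOCC[Si](C)(C)C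
F11 | step 10 | methyl 6-[2-(tert-butyldimethylsilyloxymethyl)-4,6-dimethoxyphenoxy]-4-methyl-3-(3-methylbut-2-enyl)-2-[2-(trimethylsilyl)ethoxymethoxy]benzoate | COC(=O)c1c(Oc2c(CO[Si](C)(C)C(C)(C)C)cc(OC)cc2OC)cc(C)c(CC=C(C)C)c1OCOCC[Si](C)(C)C
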